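**Plan**

- Ring atoms: C1 (quaternary; CH2OH and homofarnesyl), C2 (CH; 3-hydroxypropyl), C3 (=C7(CH3)CHO), C4 and C5 (CH2), C6 (C(CH3)OH).
- Retrosynthesis: CHO back to CH2OPMB, the C6 carbinol back to a C6 ketone (via methylidene and spiro-epoxide), hydroxypropyl back to vinyl, CH2OH back to CO2Me. Then C3–C4 and C7–CH3 are cut together (cyclohexanone to acyclic vinyl ketone–alkyne), then C1–C2 (allylic alkylation), then the C1–side-chain bond (acetoacetate alkylation).
- Enabling feature: the exocyclic tetrasubstituted C3=C7 alkene (CHO cis to C2, CH3 cis to C4) is the syn adduct of C4 and CH3 across a C3≡C7 alkyne. C2 and the quaternary C1 hold that alkyne 1,7 to the vinyl ketone C4=C5–C6(=O), and the ring so closed is the only ring of the target.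
- Forward: farnesol gives homofarnesyl iodide, which alkylates methyl acetoacetate; propargyl alcohol gives an E-enynyl carbonate; iridium joins the two; Mannich methylenation gives the vinyl ketone; nickel/CH3ZnCl/Me3SiCl closes the carbocycle; seven steps adjust oxidation levels.
- Stereochemistry: C2 and C1 from the iridium-catalysed allylation (ligand and chelated enolate); C3=C7 geometry from syn carbometalation; C6 from hydroxyl-directed epoxidation cis to the C1 CH2OH, then hydride opening; the chain E-alkenes from farnesol.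

Key step: step 13

Assumption: in step 11 the phosphoramidite antipode used is the one that gives (R) at C2 (nucleophile anti to iridium), and the C1 configuration is taken to follow the facial preference of lithium-chelated acyclic α-alkyl β-keto ester enolates.

**Route**

Step 1
Reactants: 1 (2E,6E)-farnesol
Product: 2 (2E,6E)-farnesal
Conditions: MnO2 (activated), CH2Cl2, rt
Reagents that add atoms: none
Why: Allylic oxidation with MnO2 stops at the enal and leaves the isolated trisubstituted alkenes and the 2E geometry untouched.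

Step 2
Reactants: 2 (2E,6E)-farnesal
Product: 3 (3E,7E)-4,8,12-trimethyltrideca-1,3,7,11-tetraene
Conditions: Ph3PCH3Br, KOt-Bu, THF, 0 °C to rt
Reagents that add atoms: methyltriphenylphosphonium bromide, C[P+](c1ccccc1)(c1ccccc1)c1ccccc1.[Br-]
Why: Wittig methylenation of the enal with the non-stabilised ylide gives the terminal 1,3-diene without touching the 3E alkene.

Step 3
Reactants: 3 (3E,7E)-4,8,12-trimethyltrideca-1,3,7,11-tetraene
Product: 5 (3E,7E)-homofarnesol [(3E,7E)-4,8,12-trimethyltrideca-3,7,11-trien-1-ol], via 9-homofarnesyl-9-borabicyclo[3.3.1]nonane 4 (not isolated)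
Conditions: 9-BBN, THF, 0 °C to rt; then NaOH, H2O2, 0 °C
Reagents that add atoms: hydrogen peroxide, OO
Why: Hydroboration–oxidation: 9-BBN adds anti-Markovnikov to the only monosubstituted alkene far faster than to the trisubstituted ones, and oxidation of the borane gives the primary homoallylic alcohol.

Step 4
Reactants: 5 (3E,7E)-homofarnesol
Product: 6 (3E,7E)-homofarnesyl iodide [(6E,10E)-13-iodo-2,6,10-trimethyltrideca-2,6,10-triene]
Conditions: PPh3, I2, imidazole, CH2Cl2, 0 °C
Reagents that add atoms: iodine, II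
Why: Appel-type iodination displaces the oxyphosphonium group of the primary alcohol by iodide (SN2) under neutral conditions that spare the alkenes.

Step 5
Reactants: 6 (3E,7E)-homofarnesyl iodide; 7 methyl acetoacetate
Product: 8 methyl (5E,9E)-2-acetyl-6,10,14-trimethylpentadeca-5,9,13-trienoate (racemic at C2)
Conditions: NaH, THF/DMF, 0 to 60 °C (7 in excess)
Reagents that add atoms: none
Why: Acetoacetic ester alkylation: the sodium enolate is C-alkylated by the primary iodide, and the excess of keto ester suppresses dialkylation.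

Step 6
Reactants: 9 propargyl alcohol
Product: 10 1-methoxy-4-[(prop-2-yn-1-yloxy)methyl]benzene (4-methoxybenzyl propargyl ether)
Conditions: NaH, 4-methoxybenzyl chloride, n-Bu4NI (cat.), THF, 0 °C to rt
Reagents that add atoms: 4-methoxybenzyl chloride, COc1ccc(CCl)cc1
Why: Williamson ether synthesis on the alkoxide; NaH does not deprotonate the alkyne C–H.

Step 7
Reactants: 10 4-methoxybenzyl propargyl ether
Product: 11 4-[(4-methoxyphenyl)methoxy]but-2-ynal
Conditions: n-BuLi, THF, −78 °C; DMF; then inverse quench into aq. KH2PO4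
Reagents that add atoms: N,N-dimethylformamide, CN(C)C=O
Why: Formylation of the lithium acetylide with DMF, the buffered inverse quench releasing the ynal without conjugate addition of dimethylamine.

Step 8
Reactants: 11 4-[(4-methoxyphenyl)methoxy]but-2-ynal
Product: 12 ethyl (2E)-6-[(4-methoxyphenyl)methoxy]hex-2-en-4-ynoate
Conditions: (EtO)2P(O)CH2CO2Et, NaH, THF, −78 to 0 °C
Reagents that add atoms: triethyl phosphonoacetate, CCOC(=O)CP(=O)(OCC)OCC
Why: Horner–Wadsworth–Emmons olefination with the stabilised phosphonate anion gives the E-enoate selectively.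

Step 9
Reactants: 12 ethyl (2E)-6-[(4-methoxyphenyl)methoxy]hex-2-en-4-ynoate
Product: 13 (2E)-6-[(4-methoxyphenyl)methoxy]hex-2-en-4-yn-1-ol
Conditions: i-Bu2AlH, CH2Cl2, −78 °C; aq. KNaC4H4O6 (tartrate) work-up
Reagents that add atoms: none
Why: 1,2-Reduction of the conjugated ester by the aluminium hydride at low temperature gives the allylic alcohol and leaves alkyne, alkene and PMB ether alone.

Step 10
Reactants: 13 (2E)-6-[(4-methoxyphenyl)methoxy]hex-2-en-4-yn-1-ol
Product: 14 methyl (2E)-6-[(4-methoxyphenyl)methoxy]hex-2-en-4-yn-1-yl carbonate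
Conditions: ClCO2Me, pyridine, CH2Cl2, 0 °C
Reagents that add atoms: methyl chloroformate, COC(=O)Cl
Why: Acylation of the primary allylic alcohol installs the carbonate leaving group needed for ionisation by iridium.

Step 11
Reactants: 8 methyl (5E,9E)-2-acetyl-6,10,14-trimethylpentadeca-5,9,13-trienoate; 14 methyl (2E)-6-[(4-methoxyphenyl)methoxy]hex-2-en-4-yn-1-yl carbonate
Product: 15 methyl (2R,5E,9E)-2-acetyl-2-[(3R)-6-[(4-methoxyphenyl)methoxy]hex-1-en-4-yn-3-yl]-6,10,14-trimethylpentadeca-5,9,13-trienoate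
Conditions: [Ir(cod)Cl]2 (2 mol %), BINOL-derived N-aryl phosphoramidite (4 mol %), TBD (10 mol %), LiOt-Bu, THF, 25 °C
Reagents that add atoms: none
Why: Iridium-catalysed asymmetric allylic alkylation of an acyclic α-alkyl β-keto ester: the cyclometallated iridium–phosphoramidite complex ionises the linear carbonate and directs the lithium-chelated enolate to the alkynyl-bearing allyl terminus anti to the metal, so that the ligand sets C2 and the approach of the chelated Z-enolate to that allyl face sets the quaternary C1 relative to C2.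

Step 12
Reactants: 15 methyl ketone (Ir-allylation product)
Product: 17 methyl (2R,5E,9E)-2-[(3R)-6-[(4-methoxyphenyl)methoxy]hex-1-en-4-yn-3-yl]-6,10,14-trimethyl-2-(prop-2-enoyl)pentadeca-5,9,13-trienoate, via Mannich base 16 (not isolated)
Conditions: (CH2O)n, i-Pr2NH2+ CF3CO2−, CF3CO2H (cat.), THF, reflux
Reagents that add atoms: paraformaldehyde (formaldehyde), C=O
Why: Mannich methylenation: the acetyl CH3, the only enolisable position next to the quaternary C1, condenses with the iminium ion, and the β-amino ketone loses the amine on heating to give the vinyl ketone under conditions too mild to isomerise the skipped enyne at C2.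

Step 13
Reactants: 17 acyclic vinyl ketone–alkyne β-keto ester
Product: 19 methyl (1R,2R,3Z)-2-ethenyl-3-{1-[(4-methoxyphenyl)methoxy]propan-2-ylidene}-6-oxo-1-[(3E,7E)-4,8,12-trimethyltrideca-3,7,11-trien-1-yl]cyclohexane-1-carboxylate, via trimethylsilyl enol ether 18 (not isolated)
Conditions: Ni(cod)2 (10 mol %), CH3ZnCl (2 M in THF), Me3SiCl, THF, 0 °C to rt; then 1 M HCl, THF, 0 °C
Reagents that add atoms: chloro(methyl)zinc, C[Zn]Cl
Why: Proposed new method: zerovalent nickel and Me3SiCl convert the s-trans vinyl ketone into an η3-1-siloxyallyl nickel chloride (divalent nickel), whose unhindered terminus C4 adds with nickel across the tethered alkyne in a syn insertion to form C3–C4 and an alkenylnickel at C7, after which methyl transfer from zinc and reductive elimination form C7–CH3 and return zerovalent nickel. The closest known reactions are the nickel-catalysed alkylative cyclization of alkynyl enones with organozincs (known for tethers at the enone β-carbon) and the intermolecular nickel/Me3SiCl coupling of s-trans cyclic enones, alkynes and methylzinc reagents; closure through a tether on the carbonyl carbon is the untested element. The silyl chloride is added because this mode cannot use the usual oxygen-bound nickelacycle, an enolate oxygen on C6 being unable to reach C7 across the ring. The six-membered ring closes 6-exo-dig at the alkyne and endo with respect to the enone (C6 inside the ring); no stereocentre is created, and the Z alkene (CH2OPMB cis to C2, CH3 cis to C4) follows from the syn addition of carbon and nickel. Six- rather than five-membered closure rests on bond formation at the allyl terminus C4 and not at C5, and cyclization over plain conjugate methylation on intramolecular alkyne insertion outrunning methyl transfer; the quaternary C1 favours the folded conformer, and C1 and C2 are not touched. Acid work-up hydrolyses silyl enol ether 18 to the ketone.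

Step 14
Reactants: 19 cyclohexanone β-keto ester
Product: 20 methyl (1R,2R,3Z)-2-ethenyl-3-{1-[(4-methoxyphenyl)methoxy]propan-2-ylidene}-6-methylidene-1-[(3E,7E)-4,8,12-trimethyltrideca-3,7,11-trien-1-yl]cyclohexane-1-carboxylate
Conditions: Ph3PCH3Br, KOt-Bu, toluene, rt to 80 °C
Reagents that add atoms: methyltriphenylphosphonium bromide, C[P+](c1ccccc1)(c1ccccc1)c1ccccc1.[Br-]
Why: Wittig methylenation of the hindered ketone; C1 is non-enolisable and the ester is inert to the ylide.

Step 15
Reactants: 20 methylidene ester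
Product: 21 methyl (1R,2R,3Z)-3-{1-[(4-methoxyphenyl)methoxy]propan-2-ylidene}-6-methylidene-2-(3-oxopropyl)-1-[(3E,7E)-4,8,12-trimethyltrideca-3,7,11-trien-1-yl]cyclohexane-1-carboxylate
Conditions: Rh(acac)(CO)2 (1 mol %), BIPHEPHOS (2 mol %), CO/H2 (1:1, 5 bar), toluene, 60 °C
Reagents that add atoms: carbon monoxide, [C-]#[O+]
Why: Rhodium-catalysed hydroformylation with a wide-bite-angle bisphosphite is selective for the monosubstituted alkene and for the linear aldehyde, the 1,1-di-, tri- and tetrasubstituted alkenes reacting far more slowly.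

Step 16
Reactants: 21 aldehyde ester
Product: 22 [(1R,2R,3Z)-2-(3-hydroxypropyl)-3-{1-[(4-methoxyphenyl)methoxy]propan-2-ylidene}-6-methylidene-1-[(3E,7E)-4,8,12-trimethyltrideca-3,7,11-trien-1-yl]cyclohexyl]methanol
Conditions: LiAlH4, THF, 0 °C to rt; aq. NaOH work-up
Reagents that add atoms: none
Why: LiAlH4 reduces the aldehyde and the hindered methyl ester to the two primary alcohols in one operation.

Step 17
Reactants: 22 diol
Product: 23 3-[(3S,4S,5R,6Z)-4-(hydroxymethyl)-6-{1-[(4-methoxyphenyl)methoxy]propan-2-ylidene}-4-[(3E,7E)-4,8,12-trimethyltrideca-3,7,11-trien-1-yl]-1-oxaspiro[2.5]octan-5-yl]propan-1-ol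
Conditions: VO(acac)2 (5 mol %), t-BuOOH, CH2Cl2, 0 °C
Reagents that add atoms: tert-butyl hydroperoxide, CC(C)(C)OO
Why: Hydroxyl-directed epoxidation: the vanadium alkoxide of the C1 hydroxymethyl group delivers oxygen to the homoallylic C6 methylidene on the face cis to CH2OH, which sets C6, while alkenes without a nearby hydroxyl react more slowly.

Step 18
Reactants: 23 spiro-epoxide
Product: 24 (1S,2S,3R,4Z)-2-(hydroxymethyl)-3-(3-hydroxypropyl)-4-{1-[(4-methoxyphenyl)methoxy]propan-2-ylidene}-1-methyl-2-[(3E,7E)-4,8,12-trimethyltrideca-3,7,11-trien-1-yl]cyclohexan-1-ol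
Conditions: LiBHEt3, THF, 0 °C to rt; then H2O
Reagents that add atoms: none
Why: Hydride opens the epoxide by SN2 attack at the unhindered CH2 terminus, so the C6–O bond and the configuration of the tertiary alcohol are retained.

Step 19
Reactants: 24 PMB-protected triol
Product: 25 (1S,2S,3R,4Z)-2-(hydroxymethyl)-4-(1-hydroxypropan-2-ylidene)-3-(3-hydroxypropyl)-1-methyl-2-[(3E,7E)-4,8,12-trimethyltrideca-3,7,11-trien-1-yl]cyclohexan-1-ol
Conditions: DDQ, CH2Cl2/pH 7 phosphate buffer, 0 °C
Reagents that add atoms: none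
Why: Oxidative cleavage of the 4-methoxybenzyl ether by DDQ in wet buffered solvent frees the allylic alcohol without acid that could isomerise the alkenes.

Step 20
Reactants: 25 tetraol
Product: 26 (2Z)-2-[(2R,3S,4S)-4-hydroxy-3-(hydroxymethyl)-2-(3-hydroxypropyl)-4-methyl-3-[(3E,7E)-4,8,12-trimethyltrideca-3,7,11-trien-1-yl]cyclohexylidene]propanal (CNP0284886.1)
Conditions: MnO2, CH2Cl2, rt
Reagents that add atoms: none
Why: MnO2 oxidises only the allylic primary alcohol to the enal, leaving the two saturated primary alcohols, the tertiary alcohol and the alkene geometry untouched.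

**Compound list**

1 | (2E,6E)-farnesol | CC(C)=CCC/C(C)=C/CC/C(C)=C/CO | starting material
2 | (2E,6E)-farnesal | CC(C)=CCC/C(C)=C/CC/C(C)=C/C=O | intermediate
3 | (3E,7E)-4,8,12-trimethyltrideca-1,3,7,11-tetraene | CC(C)=CCC/C(C)=C/CC/C(C)=C/C=C | intermediate
4 | 9-[(3E,7E)-4,8,12-trimethyltrideca-3,7,11-trien-1-yl]-9-borabicyclo[3.3.1]nonane | CC(C)=CCC/C(C)=C/CC/C(C)=C/CCB1C2CCCC1CCC2 | intermediate (not isolated)
5 | (3E,7E)-homofarnesol | CC(C)=CCC/C(C)=C/CC/C(C)=C/CCO | intermediate
6 | (3E,7E)-homofarnesyl iodide | CC(C)=CCC/C(C)=C/CC/C(C)=C/CCI | intermediate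
7 | methyl acetoacetate | CC(=O)CC(=O)OC | starting material
8 | methyl (5E,9E)-2-acetyl-6,10,14-trimethylpentadeca-5,9,13-trienoate (racemic) | CC(C)=CCC/C(C)=C/CC/C(C)=C/CCC(C(C)=O)C(=O)OC | intermediate
9 | propargyl alcohol | C#CCO | starting material
10 | 1-methoxy-4-[(prop-2-yn-1-yloxy)methyl]benzene | C#CCOCc1ccc(OC)cc1 | intermediate
11 | 4-[(4-methoxyphenyl)methoxy]but-2-ynal | O=CC#CCOCc1ccc(OC)cc1 | intermediate
12 | ethyl (2E)-6-[(4-methoxyphenyl)methoxy]hex-2-en-4-ynoate | CCOC(=O)/C=C/C#CCOCc1ccc(OC)cc1 | intermediate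
13 | (2E)-6-[(4-methoxyphenyl)methoxy]hex-2-en-4-yn-1-ol | OC/C=C/C#CCOCc1ccc(OC)cc1 | intermediate
14 | methyl (2E)-6-[(4-methoxyphenyl)methoxy]hex-2-en-4-yn-1-yl carbonate | COC(=O)OC/C=C/C#CCOCc1ccc(OC)cc1 | intermediate
15 | methyl (2R,5E,9E)-2-acetyl-2-[(3R)-6-[(4-methoxyphenyl)methoxy]hex-1-en-4-yn-3-yl]-6,10,14-trimethylpentadeca-5,9,13-trienoate | CC(C)=CCC/C(C)=C/CC/C(C)=C/CC[C@@](C(C)=O)(C(=O)OC)[C@H](C=C)C#CCOCc1ccc(OC)cc1 | intermediate
16 | Mannich base: methyl (2R,5E,9E)-2-[3-(diisopropylamino)propanoyl]-2-[(3R)-6-[(4-methoxyphenyl)methoxy]hex-1-en-4-yn-3-yl]-6,10,14-trimethylpentadeca-5,9,13-trienoate | CC(C)=CCC/C(C)=C/CC/C(C)=C/CC[C@@](C(=O)CCN(C(C)C)C(C)C)(C(=O)OC)[C@H](C=C)C#CCOCc1ccc(OC)cc1 | intermediate (not isolated)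
17 | methyl (2R,5E,9E)-2-[(3R)-6-[(4-methoxyphenyl)methoxy]hex-1-en-4-yn-3-yl]-6,10,14-trimethyl-2-(prop-2-enoyl)pentadeca-5,9,13-trienoate | CC(C)=CCC/C(C)=C/CC/C(C)=C/CC[C@@](C(=O)C=C)(C(=O)OC)[C@H](C=C)C#CCOCc1ccc(OC)cc1 | intermediate (key-step precursor)
18 | trimethylsilyl enol ether of 19 (C5=C6, OSiMe3 on C6; 1R,2R,3Z) | CC(C)=CCC/C(C)=C/CC/C(C)=C/CC[C@@]1(C(=O)OC)[C@H](C=C)/C(=C(/C)COCc2ccc(OC)cc2)CC=C1O[Si](C)(C)C | intermediate (not isolated)
19 | methyl (1R,2R,3Z)-2-ethenyl-3-{1-[(4-methoxyphenyl)methoxy]propan-2-ylidene}-6-oxo-1-[(3E,7E)-4,8,12-trimethyltrideca-3,7,11-trien-1-yl]cyclohexane-1-carboxylate | CC(C)=CCC/C(C)=C/CC/C(C)=C/CC[C@@]1(C(=O)OC)[C@H](C=C)/C(=C(/C)COCc2ccc(OC)cc2)CCC1=O | intermediate (key-step product)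
20 | methyl (1R,2R,3Z)-2-ethenyl-3-{1-[(4-methoxyphenyl)methoxy]propan-2-ylidene}-6-methylidene-1-[(3E,7E)-4,8,12-trimethyltrideca-3,7,11-trien-1-yl]cyclohexane-1-carboxylate | CC(C)=CCC/C(C)=C/CC/C(C)=C/CC[C@@]1(C(=O)OC)[C@H](C=C)/C(=C(/C)COCc2ccc(OC)cc2)CCC1=C | intermediate
21 | methyl (1R,2R,3Z)-3-{1-[(4-methoxyphenyl)methoxy]propan-2-ylidene}-6-methylidene-2-(3-oxopropyl)-1-[(3E,7E)-4,8,12-trimethyltrideca-3,7,11-trien-1-yl]cyclohexane-1-carboxylate | CC(C)=CCC/C(C)=C/CC/C(C)=C/CC[C@@]1(C(=O)OC)[C@H](CCC=O)/C(=C(/C)COCc2ccc(OC)cc2)CCC1=C | intermediate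
22 | [(1R,2R,3Z)-2-(3-hydroxypropyl)-3-{1-[(4-methoxyphenyl)methoxy]propan-2-ylidene}-6-methylidene-1-[(3E,7E)-4,8,12-trimethyltrideca-3,7,11-trien-1-yl]cyclohexyl]methanol | CC(C)=CCC/C(C)=C/CC/C(C)=C/CC[C@@]1(CO)[C@H](CCCO)/C(=C(/C)COCc2ccc(OC)cc2)CCC1=C | intermediate
23 | 3-[(3S,4S,5R,6Z)-4-(hydroxymethyl)-6-{1-[(4-methoxyphenyl)methoxy]propan-2-ylidene}-4-[(3E,7E)-4,8,12-trimethyltrideca-3,7,11-trien-1-yl]-1-oxaspiro[2.5]octan-5-yl]propan-1-ol | CC(C)=CCC/C(C)=C/CC/C(C)=C/CC[C@@]1(CO)[C@H](CCCO)/C(=C(/C)COCc2ccc(OC)cc2)CC[C@]13OC3 | intermediate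
24 | (1S,2S,3R,4Z)-2-(hydroxymethyl)-3-(3-hydroxypropyl)-4-{1-[(4-methoxyphenyl)methoxy]propan-2-ylidene}-1-methyl-2-[(3E,7E)-4,8,12-trimethyltrideca-3,7,11-trien-1-yl]cyclohexan-1-ol | CC(C)=CCC/C(C)=C/CC/C(C)=C/CC[C@@]1(CO)[C@H](CCCO)/C(=C(/C)COCc2ccc(OC)cc2)CC[C@]1(C)O | intermediate
25 | (1S,2S,3R,4Z)-2-(hydroxymethyl)-4-(1-hydroxypropan-2-ylidene)-3-(3-hydroxypropyl)-1-methyl-2-[(3E,7E)-4,8,12-trimethyltrideca-3,7,11-trien-1-yl]cyclohexan-1-ol | CC(C)=CCC/C(C)=C/CC/C(C)=C/CC[C@@]1(CO)[C@H](CCCO)/C(=C(/C)CO)CC[C@]1(C)O | intermediate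
26 | (2Z)-2-[(2R,3S,4S)-4-hydroxy-3-(hydroxymethyl)-2-(3-hydroxypropyl)-4-methyl-3-[(3E,7E)-4,8,12-trimethyltrideca-3,7,11-trien-1-yl]cyclohexylidene]propanal | CC(C)=CCC/C(C)=C/CC/C(C)=C/CC[C@@]1(CO)[C@H](CCCO)/C(=C(/C)C=O)CC[C@]1(C)O | target

**Step count and risks**

Total: 20 steps. Longest linear sequence: 15 steps (steps 1–5 and 11–20; the branch of steps 6–10 and 11–20 is equally long).

Most likely to fail:

1. Step 13 (nickel cyclization). Methyl transfer to the siloxyallyl nickel species may outrun alkyne insertion, which would give plain conjugate methylation of the vinyl ketone. The ring may also fail to close in the carbonyl-inside mode. The fallback uses known reaction types only; it sets out from methyl ketone 15 and returns at ketone 19. Formylation of the kinetic lithium enolate of 15 (LiN(SiMe3)2, THF, −78 °C; then CF3CH2OCHO) would give the Z-hydroxymethylene ketone F1. Triflation of its sodium chelate (NaH, PhNTf2) would give the (Z)-β-triflyloxy enone F2. A palladium cascade (Pd(PPh3)4, trimethylboroxine, K2CO3, dioxane, 80 °C) of oxidative addition at C4, syn 6-exo-dig carbopalladation of the alkyne and Suzuki methylation at C7 would give the 2,4-dienone F3 with the same C3=C7 geometry. Conjugate reduction of its disubstituted C4=C5 bond with [(Ph3P)CuH]6, hydride going to the less substituted β-carbon C4, would then give 19.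

2. Step 11 (iridium allylation). The fully substituted enolate may attack the alkynyl-bearing allyl terminus slowly, with leakage to the linear product, and the two enolate faces may be poorly distinguished (C1 epimer). The fallback sets out from methyl acetoacetate 7 and carbonate 14 and returns at 15. The same iridium catalyst would first allylate the unsubstituted keto ester, the best precedented case, in which only C2 is set, to give methyl (3S)-2-acetyl-3-ethenyl-6-[(4-methoxyphenyl)methoxy]hex-4-ynoate F4. Its sodium enolate (NaH, DMF) would then be alkylated with iodide 6. The quaternary centre would thus arise under control of the neighbouring C2 centre and not of the catalyst, and the C1 epimer would be removed by chromatography if it forms.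

3. Step 17 (directed epoxidation). Oxygen may be delivered to the tetrasubstituted C3=C7 alkene, which is bishomoallylic to the same hydroxyl, or to the wrong face of the methylidene group. The epoxy alcohol may also close to a tetrahydrofuran. The fallback sets out from ketone 19 and returns at triol 24, bypassing steps 14, 17 and 18. Addition of CH3MgBr/CeCl3 (THF, −78 °C) to the C6 ketone would give the tertiary alcohol F5. Attack is expected from the face opposite the C2 vinyl group, which allylic strain against CH2OPMB holds axial. Hydroformylation under the conditions of step 15 would give aldehyde F6, and LiAlH4 would reduce ester and aldehyde to 24.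

**Further compounds**

F1 | step 13 | methyl (2R,5E,9E)-2-[(2Z)-3-hydroxyprop-2-enoyl]-2-[(3R)-6-[(4-methoxyphenyl)methoxy]hex-1-en-4-yn-3-yl]-6,10,14-trimethylpentadeca-5,9,13-trienoate | CC(C)=CCC/C(C)=C/CC/C(C)=C/CC[C@@](C(=O)/C=C\O)(C(=O)OC)[C@H](C=C)C#CCOCc1ccc(OC)cc1
F2 | step 13 | methyl (2R,5E,9E)-2-[(3R)-6-[(4-methoxyphenyl)methoxy]hex-1-en-4-yn-3-yl]-6,10,14-trimethyl-2-[(2Z)-3-(trifluoromethanesulfonyloxy)prop-2-enoyl]pentadeca-5,9,13-trienoate | CC(C)=CCC/C(C)=C/CC/C(C)=C/CC[C@@](C(=O)/C=C\OS(=O)(=O)C(F)(F)F)(C(=O)OC)[C@H](C=C)C#CCOCc1ccc(OC)cc1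
F3 | step 13 | methyl (1R,6R,5Z)-6-ethenyl-5-{1-[(4-methoxyphenyl)methoxy]propan-2-ylidene}-2-oxo-1-[(3E,7E)-4,8,12-trimethyltrideca-3,7,11-trien-1-yl]cyclohex-3-ene-1-carboxylate | CC(C)=CCC/C(C)=C/CC/C(C)=C/CC[C@@]1(C(=O)OC)[C@H](C=C)/C(=C(/C)COCc2ccc(OC)cc2)C=CC1=O
F4 | step 11 | methyl (3S)-2-acetyl-3-ethenyl-6-[(4-methoxyphenyl)methoxy]hex-4-ynoate | CC(=O)C(C(=O)OC)[C@H](C=C)C#CCOCc1ccc(OC)cc1
F5 | step 17 | methyl (1R,2R,3Z,6S)-2-ethenyl-6-hydroxy-3-{1-[(4-methoxyphenyl)methoxy]propan-2-ylidene}-6-methyl-1-[(3E,7E)-4,8,12-trimethyltrideca-3,7,11-trien-1-yl]cyclohexane-1-carboxylate | CC(C)=CCC/C(C)=C/CC/C(C)=C/CC[C@@]1(C(=O)OC)[C@H](C=C)/C(=C(/C)COCc2ccc(OC)cc2)CC[C@]1(C)O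
F6 | step 17 | methyl (1R,2R,3Z,6S)-6-hydroxy-3-{1-[(4-methoxyphenyl)methoxy]propan-2-ylidene}-6-methyl-2-(3-oxopropyl)-1-[(3E,7E)-4,8,12-trimethyltrideca-3,7,11-trien-1-yl]cyclohexane-1-carboxylate | CC(C)=CCC/C(C)=C/CC/C(C)=C/CC[C@@]1(C(=O)OC)[C@H](CCC=O)/C(=C(/C)COCc2ccc(OC)cc2)CC[C@]1(C)O
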